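## Retrosynthetic overview
1. The last bond made is the O-methyl bond at the chelated 5-OH of (2S)-5-hydroxy-6,7,8,4'-tetramethoxyflavanone.
2. Key disconnection: rings C and A both open to one β-hydroxy ynone that carries a 2,3,4-trimethoxycyclobutenone on its alkyne terminus. In the forward direction, 6-endo O-cyclisation closes ring C first. Then 4π opening and 6π closure of the cyclobutenone builds ring A onto the new C4a=C8a alkene in the same flask.
3. C2–C3: a catalytic asymmetric Mukaiyama aldol on 4-methoxybenzaldehyde (ring B, bought) sets the only stereocentre.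
4. C8–C8a: an acetylide adds to dimethyl squarate, whose four carbons become C5–C8 with all four oxygens in place. The C3–C4–C4a–C8a unit is but-3-yn-2-one, masked and activated at once as its silyl enol ether.

Assumption: flavanone numbering (O1, C2 … C8a) is used for atoms throughout. The extra stereocentre at C4 of each cyclobutenone intermediate is left uncontrolled, because it ends as the planar C8 of ring A.

## Route

Step 1
Reactants: 1 but-3-yn-2-one
Product: 2 tert-butyl(but-1-en-3-yn-2-yloxy)dimethylsilane
Conditions: TBSOTf (1.05 equiv), Et3N (1.3 equiv), Et2O, −78 to 0 °C; distil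
Reagents that add atoms: tert-butyldimethylsilyl triflate (TBSOTf), CC(C)(C)[Si](C)(C)OS(=O)(=O)C(F)(F)F
Why: Soft enolisation (silyl triflate/amine silyl enol ether formation) at the only enolisable position masks the ketone against the acetylide chemistry of step 2 and already provides the nucleophile for the later Mukaiyama aldol.

Step 2
Reactants: 2 tert-butyl(but-1-en-3-yn-2-yloxy)dimethylsilane; 3 dimethyl squarate
Product: 6 4-{3-[(tert-butyldimethylsilyl)oxy]but-3-en-1-yn-1-yl}-2,3,4-trimethoxycyclobut-2-en-1-one (racemic), via lithium acetylide 4 (not isolated), via lithium alkoxide 5 (not isolated)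
Conditions: n-BuLi (1.0 equiv), THF, −78 °C; add to 3 (1.05 equiv), THF, −78 °C; MeOTf (1.3 equiv), −78 to −20 °C; aq NaHCO3; Et3N-washed silica, keep below 40 °C
Reagents that add atoms: methyl triflate (MeOTf), COS(=O)(=O)C(F)(F)F
Why: Hard lithium acetylides add 1,2 to one carbonyl of squarate esters, and MeOTf O-methylates the tertiary lithium alkoxide far faster than it touches the silyl enol ether (squarate 1,2-addition with alkoxide capture, the standard entry to Moore precursors); the new quaternary centre is racemic and is erased in step 4.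

Step 3
Reactants: 6 4-{3-[(tert-butyldimethylsilyl)oxy]but-3-en-1-yn-1-yl}-2,3,4-trimethoxycyclobut-2-en-1-one; 7 4-methoxybenzaldehyde
Product: 9 4-[(5S)-5-hydroxy-5-(4-methoxyphenyl)-3-oxopent-1-yn-1-yl]-2,3,4-trimethoxycyclobut-2-en-1-one (about 1:1 epimers at the cyclobutenone carbon), via trichlorosilyl ether 8 (not isolated)
Conditions: SiCl4 (1.5 equiv), (S,S)-CH2[CH2CH2N(Me)P(O)(N,N'-dimethyl-1,1'-binaphthyl-2,2'-diamido)]2 (5 mol %), i-Pr2NEt (0.2 equiv), CH2Cl2, −78 °C; cold sat. aq NaHCO3
Reagents that add atoms: none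
Why: In this Lewis-base-activated SiCl4 Mukaiyama aldol the chiral phosphoramide-bound silyl cation binds the electron-rich aldehyde (the best substrate class for this catalyst) and leaves its Si face open to the enol silane in an open transition state, which sets C2 as (S), while the remote racemic cyclobutenone centre has no say.

Step 4 (key step)
Reactants: 9 4-[(5S)-5-hydroxy-5-(4-methoxyphenyl)-3-oxopent-1-yn-1-yl]-2,3,4-trimethoxycyclobut-2-en-1-one
Product: 13 (2S)-5-hydroxy-6,7,8-trimethoxy-2-(4-methoxyphenyl)chroman-4-one, via pyranonyl cyclobutenone 10 (not isolated), via dienylketene 11 (not isolated), via cyclohexadienone 12 (not isolated)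
Conditions: Ph3PAuNTf2 (5 mol %), 2,6-di-tert-butylpyridine (10 mol %), dry toluene (0.02 M), Ar, 23 °C, 1 h; then 110 °C, 2 h, same flask
Reagents that add atoms: none
Why: Proposed new method: a 6-endo-dig oxa-Michael cycloisomerisation of the β-hydroxy ynone, catalysed by monovalent gold, closes ring C without touching the C2–O bond, so (S) is retained, and turns the 4-alkynyl- into a 4-alkenylcyclobutenone before any alkyne-type diradical chemistry can start; on heating this undergoes a Moore-type benzannulation (conrotatory 4π opening with OMe rotating outward and the pyranonyl group inward, 6π closure of the electrophilic ketene carbon onto the nucleophilic α-carbon of the vinylogous ester, then enolisation driven by aromaticity and the 5-OH···O=C4 hydrogen bond) that builds ring A; the closest known reactions are the gold-catalysed cyclisation of β-hydroxy ynones to 2,3-dihydro-4H-pyran-4-ones and the thermolysis of 4-(dihydropyran-6-yl)-4-oxycyclobutenones to chroman hydroquinones, run here in tandem as a pure isomerisation.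

Step 5
Reactants: 13 (2S)-5-hydroxy-6,7,8-trimethoxy-2-(4-methoxyphenyl)chroman-4-one
Product: 14 (2S)-5,6,7,8-tetramethoxy-2-(4-methoxyphenyl)chroman-4-one
Conditions: MeI/CH2Cl2 (1:1), Ag2O (3 equiv), 4 Å sieves, 35 °C, dark
Reagents that add atoms: methyl iodide (MeI), CI
Why: Purdie-type O-methylation removes HI on the silver oxide surface without building up free phenoxide or C3 enolate, so the chelated 5-OH is alkylated while the base-triggered retro-oxa-Michael (chalcone) pathway that would racemise C2 stays closed.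

## Compound list
1 | but-3-yn-2-one | CC(=O)C#C | starting material
2 | tert-butyl(but-1-en-3-yn-2-yloxy)dimethylsilane | C=C(O[Si](C)(C)C(C)(C)C)C#C | intermediate
3 | dimethyl squarate (3,4-dimethoxycyclobut-3-ene-1,2-dione) | COC1=C(OC)C(=O)C1=O | starting material
4 | lithium acetylide of 2 (not isolated) | [Li]C#CC(=C)O[Si](C)(C)C(C)(C)C | intermediate
5 | lithium alkoxide from 1,2-addition of 4 to 3 (not isolated) | [Li]OC1(C#CC(=C)O[Si](C)(C)C(C)(C)C)C(OC)=C(OC)C1=O | intermediate
6 | 4-{3-[(tert-butyldimethylsilyl)oxy]but-3-en-1-yn-1-yl}-2,3,4-trimethoxycyclobut-2-en-1-one (racemic) | COC1(C#CC(=C)O[Si](C)(C)C(C)(C)C)C(OC)=C(OC)C1=O | intermediate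
7 | 4-methoxybenzaldehyde | COc1ccc(C=O)cc1 | starting material
8 | (S)-trichlorosilyl ether of 9 (not isolated) | COc1ccc([C@@H](O[Si](Cl)(Cl)Cl)CC(=O)C#CC2(OC)C(OC)=C(OC)C2=O)cc1 | intermediate
9 | 4-[(5S)-5-hydroxy-5-(4-methoxyphenyl)-3-oxopent-1-yn-1-yl]-2,3,4-trimethoxycyclobut-2-en-1-one (cyclobutenone carbon uncontrolled) | COc1ccc([C@@H](O)CC(=O)C#CC2(OC)C(OC)=C(OC)C2=O)cc1 | intermediate
10 | (2S)-2-(4-methoxyphenyl)-6-(1,2,3-trimethoxy-4-oxocyclobut-2-en-1-yl)-2,3-dihydro-4H-pyran-4-one (not isolated) | COc1ccc([C@@H]2CC(=O)C=C(O2)C3(OC)C(OC)=C(OC)C3=O)cc1 | intermediate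
11 | (Z)-dienylketene, 2,3,4-trimethoxy-4-[(2S)-2-(4-methoxyphenyl)-4-oxo-2,3-dihydropyran-6-yl]buta-1,3-dien-1-one (not isolated) | COc1ccc([C@@H]2CC(=O)C=C(O2)/C(OC)=C(OC)\C(OC)=C=O)cc1 | intermediate
12 | keto tautomer of 13, (2S)-6,7,8-trimethoxy-2-(4-methoxyphenyl)-2,3-dihydro-4aH-chromene-4,5-dione (C4a transient, not isolated) | COc1ccc([C@@H]2CC(=O)C3C(=O)C(OC)=C(OC)C(OC)=C3O2)cc1 | intermediate
13 | (2S)-5-hydroxy-6,7,8-trimethoxy-2-(4-methoxyphenyl)chroman-4-one | COc1ccc([C@@H]2CC(=O)c3c(O)c(OC)c(OC)c(OC)c3O2)cc1 | intermediate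
14 | (2S)-5,6,7,8,4'-pentamethoxyflavanone | COc1ccc([C@@H]2CC(=O)c3c(OC)c(OC)c(OC)c(OC)c3O2)cc1 | target

## Step count
- Total steps: 5
- Longest linear sequence: 5 (1 → 2 → 6 → 9 → 13 → 14)

## Steps most likely to fail

**Step 4.** The alkyne terminus sits next to a quaternary carbon, which may slow the 6-endo closure. Uncyclised ynone would then enter the alkynyl diradical manifold on heating. Trace acid could also dehydrate or ionise the p-methoxybenzylic C2–O bond.

The fallback sets out from 9 and returns at 13. Ring C is closed by addition–elimination instead of π-acid catalysis. Et2NH (1.2 equiv, CH2Cl2, 0 °C) adds to the ynone to give 4-[(1E,5S)-1-(diethylamino)-5-hydroxy-5-(4-methoxyphenyl)-3-oxopent-1-en-1-yl]-2,3,4-trimethoxycyclobut-2-en-1-one F1. Pyridinium tosylate in toluene at 23 °C then lets the C2 hydroxyl displace the amine to give 10. This is filtered through a short silica pad, checked for ee, and heated on its own (toluene, 110 °C, or a 150 °C flow coil) to 13.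

**Step 3.** The alkynyl group lowers the nucleophilicity of the enol silane. SiCl4 may ionise the tertiary methoxy group, and the ee may fall short. One recrystallisation of 13 is the first remedy.

The fallback sets out from 3 and returns at 9. The stereocentre is made by ketone reduction instead of C–C bond formation, and the C4–C4a bond is formed last.
- HC≡CLi (THF, −78 °C) is added to 3 and the alkoxide is capped with MeOTf to give 4-ethynyl-2,3,4-trimethoxycyclobut-2-en-1-one F2.
- In parallel, bought ethyl 3-(4-methoxyphenyl)-3-oxopropanoate F3 is reduced with RuCl[(S,S)-TsDPEN](p-cymene) in HCO2H/Et3N to ethyl (3S)-3-hydroxy-3-(4-methoxyphenyl)propanoate F4.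
- Me3Al/EtSH (CH2Cl2, 0 °C) converts F4 into S-ethyl (3S)-3-hydroxy-3-(4-methoxyphenyl)propanethioate F5.
- A thioester–alkyne coupling of F5 with F2 (PdCl2(dppf), P(2-furyl)3, CuI, Et3N/DMF, 50 °C) tolerates the free hydroxyl and gives 9. Any 10 formed in the pot is already on the path.

**Step 5.** The hydrogen-bonded, doubly ortho-substituted 5-OH may react too slowly. Any stronger base risks opening ring C and racemising C2.

The fallback sets out from 13 and returns at 14. The ketone is removed for the duration of the alkylation.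
- NaBH4 (MeOH, 0 °C) gives (2S)-6,7,8-trimethoxy-2-(4-methoxyphenyl)chromane-4,5-diol F6 (mainly 2,4-cis; C4 is erased again).
- With neither chelation nor an enolisable ketone left, MeI/K2CO3 (acetone, 23 °C) methylates the phenol to (2S)-5,6,7,8-tetramethoxy-2-(4-methoxyphenyl)chroman-4-ol F7, with no way to open ring C.
- Dess–Martin periodinane (CH2Cl2, NaHCO3) restores the ketone and gives 14.

## Further compounds
F1 | step 4 | 4-[(1E,5S)-1-(diethylamino)-5-hydroxy-5-(4-methoxyphenyl)-3-oxopent-1-en-1-yl]-2,3,4-trimethoxycyclobut-2-en-1-one | COc1ccc([C@@H](O)CC(=O)/C=C(/N(CC)CC)C2(OC)C(OC)=C(OC)C2=O)cc1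
F2 | step 3 | 4-ethynyl-2,3,4-trimethoxycyclobut-2-en-1-one | COC1(C#C)C(OC)=C(OC)C1=O
F3 | step 3 | ethyl 3-(4-methoxyphenyl)-3-oxopropanoate (bought) | CCOC(=O)CC(=O)c1ccc(OC)cc1
F4 | step 3 | ethyl (3S)-3-hydroxy-3-(4-methoxyphenyl)propanoate | COc1ccc([C@@H](O)CC(=O)OCC)cc1
F5 | step 3 | S-ethyl (3S)-3-hydroxy-3-(4-methoxyphenyl)propanethioate | COc1ccc([C@@H](O)CC(=O)SCC)cc1
F6 | step 5 | (2S)-6,7,8-trimethoxy-2-(4-methoxyphenyl)chromane-4,5-diol | COc1ccc([C@@H]2CC(O)c3c(O)c(OC)c(OC)c(OC)c3O2)cc1
F7 | step 5 | (2S)-5,6,7,8-tetramethoxy-2-(4-methoxyphenyl)chroman-4-ol | COc1ccc([C@@H]2CC(O)c3c(OC)c(OC)c(OC)c(OC)c3O2)cc1
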